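**Plan**

1. Cuts: first the interflavan bond C4(upper)–C8(lower) (Friedel–Crafts), then, in the lower epigallocatechin unit, C3–C4 (aldol) and O1–C2 (oxa-Michael) of ring C. The upper robinetinidol unit is taken from (+)-dihydrorobinetin.
2. Enabling feature: in the lower unit C4 is a benzylic CH2 on the phloroglucinol ring A, ortho to the ring oxygen O1, and C3 is an oxygen-bearing CH next to the aryl-bearing C2. Ring A plus C4 is therefore a salicylaldehyde, and C2–C3 is a cinnamaldehyde whose formyl group, a temporary helper on C3, makes C3 an enamine nucleophile.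
3. Forward: rings A and B are bought. Ring C of the lower unit is closed by amine-catalysed oxa-Michael addition and intramolecular aldol condensation (C3–C4). The helper formyl carbon is then exchanged for the 3-oxygen by Baeyer–Villiger oxidation and the flavan-3-one is reduced. The benzylated upper unit is reduced and acetylated, the halves are joined at C4–C8, and the protecting groups leave last.
4. Stereochemistry: lower C2 from the (S)-diarylprolinol silyl ether catalyst; lower C3 from hydride attack anti to the 2-aryl group (2,3-cis); upper C2 and C3 from the chiral pool; upper C4 from participation of the 3-acetoxy group (3,4-trans).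

Key step: step 3

Assumption: commercial (+)-dihydrorobinetin is the (2R,3R)-trans-dihydroflavonol, so it already carries the configurations of the upper C2 and C3 (C3 becomes 3S by name only once C4 is no longer a carbonyl).

**Route**

Step 1
Reactants: 1 3,4,5-tris(benzyloxy)benzaldehyde
Product: 2 (2E)-3-[3,4,5-tris(benzyloxy)phenyl]prop-2-enal
Conditions: Ph3P=CHCHO (1.1 equiv), toluene, 90 °C
Reagents that add atoms: (triphenylphosphoranylidene)acetaldehyde, O=CC=P(c1ccccc1)(c1ccccc1)c1ccccc1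
Why: Wittig olefination with the stabilised formylmethylene ylide should give the (E)-enal, and aldehyde 1 reacts faster than the less electrophilic product enal, which limits a second homologation.

Step 2
Reactants: 3 2,4,6-trihydroxybenzaldehyde
Product: 4 4,6-bis(benzyloxy)-2-hydroxybenzaldehyde
Conditions: BnBr (2.0 equiv), K2CO3 (2.0 equiv), DMF, 0 °C to rt
Reagents that add atoms: benzyl bromide, BrCc1ccccc1
Why: Williamson ether synthesis in which the para and one ortho phenoxide are benzylated, while the last ortho hydroxyl is held in a hydrogen bond to the formyl group and should stay free as the future ring oxygen O1.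

Step 3
Reactants: 4 4,6-bis(benzyloxy)-2-hydroxybenzaldehyde; 2 (2E)-3-[3,4,5-tris(benzyloxy)phenyl]prop-2-enal (1.2 equiv)
Product: 5 (2R)-5,7-bis(benzyloxy)-2-[3,4,5-tris(benzyloxy)phenyl]-2H-chromene-3-carbaldehyde
Conditions: (S)-2-[diphenyl(trimethylsilyloxy)methyl]pyrrolidine (20 mol %), 2-nitrobenzoic acid (20 mol %), 4 Å molecular sieves, toluene, rt; filtration through silica to remove the amine
Reagents that add atoms: none
Why: The secondary amine condenses with enal 2 to an (E)-iminium ion, the phenolic oxygen of 4 adds to its β-carbon (O1–C2 bond), and the enamine so formed attacks the neighbouring formyl carbon through its α-carbon, which forms the C3–C4 bond and closes ring C; loss of water and hydrolysis then release 5 and the catalyst. The reaction type is the amine-catalysed domino oxa-Michael/aldol condensation of salicylaldehydes with cinnamaldehydes, well known with diarylprolinol silyl ethers. Ring C, the only ring formed, is closed by the aldol step in the 6-(enolexo)-exo-trig mode, and the dehydration that follows makes the sequence irreversible. The only new stereocentre, C2, is set in the oxa-Michael step: the CPh2(OSiMe3) group of the (S)-catalyst blocks one face of the planar iminium ion, so oxygen adds to the open face and should give the 2R configuration. The step needs the cross-reaction (iminium formation from 2, not from the hydrogen-bonded, electron-rich aldehyde of 4) and O-alkylation, not C-alkylation, of ring A; the first is secured by the low electrophilicity of the 2,4,6-trioxygenated benzaldehyde, the second by its formyl group, which lowers the carbon nucleophilicity of ring A while reversible adducts drain through the irreversible aldol condensation. The formyl group left on C3 is the temporary activating group that is exchanged for the 3-oxygen in step 4.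

Step 4
Reactants: 5 (2R)-5,7-bis(benzyloxy)-2-[3,4,5-tris(benzyloxy)phenyl]-2H-chromene-3-carbaldehyde
Product: 7 (2R)-5,7-bis(benzyloxy)-2-[3,4,5-tris(benzyloxy)phenyl]-2H-chromen-3(4H)-one, via enol formate 6 (not isolated)
Conditions: 30 % aq. H2O2 (2 equiv), 2-nitrobenzeneseleninic acid (5 mol %), CH2Cl2, rt; aqueous wash; then KHCO3 (cat.), MeOH/CH2Cl2, 0 °C, short contact
Reagents that add atoms: hydrogen peroxide, OO
Why: Baeyer–Villiger oxidation of an α-substituted cinnamaldehyde-type enal by the perseleninic acid formed in the flask, in which the electron-rich vinyl carbon C3 migrates from carbon to oxygen in the peroxy hemiacetal adduct so that the helper formyl carbon is replaced by oxygen, after which mild methanolysis of the enol formate should release the ketone by protonation at C4 without touching C2.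

Step 5
Reactants: 7 (2R)-5,7-bis(benzyloxy)-2-[3,4,5-tris(benzyloxy)phenyl]-2H-chromen-3(4H)-one
Product: 8 (2R,3R)-5,7-bis(benzyloxy)-2-[3,4,5-tris(benzyloxy)phenyl]-3,4-dihydro-2H-chromen-3-ol (penta-O-benzyl-epigallocatechin, 2,3-cis)
Conditions: LiBH(s-Bu)3 (L-Selectride), LiBr, THF, −78 °C; then H2O
Reagents that add atoms: none
Why: Ketone reduction with a bulky trialkylborohydride, which attacks C3 from the face anti to the 2-aryl group and should give the 2,3-cis alcohol (3R), as established for benzylated flavan-3-ones.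

Step 6
Reactants: 9 (+)-dihydrorobinetin, (2R,3R)-3,7-dihydroxy-2-(3,4,5-trihydroxyphenyl)-2,3-dihydro-4H-chromen-4-one
Product: 10 (2R,3R)-7-(benzyloxy)-3-hydroxy-2-[3,4,5-tris(benzyloxy)phenyl]-2,3-dihydro-4H-chromen-4-one
Conditions: BnBr (4.4 equiv), K2CO3 (4.4 equiv), DMF, rt, argon
Reagents that add atoms: benzyl bromide, BrCc1ccccc1
Why: Williamson ether synthesis of the four phenols, in which the secondary 3-hydroxyl next to the ketone is not ionised by K2CO3 at room temperature and should stay free, while exclusion of air protects the pyrogallol ring.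

Step 7
Reactants: 10 (2R,3R)-7-(benzyloxy)-3-hydroxy-2-[3,4,5-tris(benzyloxy)phenyl]-2,3-dihydro-4H-chromen-4-one
Product: 11 (2R,3S,4R)-7-(benzyloxy)-2-[3,4,5-tris(benzyloxy)phenyl]-3,4-dihydro-2H-chromene-3,4-diol (2,3-trans-3,4-trans)
Conditions: NaBH4, THF/MeOH, 0 °C
Reagents that add atoms: none
Why: Hydride reduction of the aryl ketone, known for 2,3-trans-dihydroflavonols to give mainly the 2,3-trans-3,4-trans diol (4R), where the C4 configuration has no bearing because C4 is ionised in step 9.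

Step 8
Reactants: 11 (2R,3S,4R)-7-(benzyloxy)-2-[3,4,5-tris(benzyloxy)phenyl]-3,4-dihydro-2H-chromene-3,4-diol
Product: 12 (2R,3R,4R)-7-(benzyloxy)-2-[3,4,5-tris(benzyloxy)phenyl]-3,4-dihydro-2H-chromene-3,4-diyl diacetate (same spatial arrangement as 11)
Conditions: Ac2O, pyridine, DMAP (cat.), CH2Cl2, 0 °C to rt
Reagents that add atoms: acetic anhydride, CC(=O)OC(C)=O
Why: Pyridine/DMAP-mediated acetylation of both hydroxyls, which provides at once the leaving group at the benzylic C4 and the participating ester at C3.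

Step 9
Reactants: 12 (2R,3R,4R)-7-(benzyloxy)-2-[3,4,5-tris(benzyloxy)phenyl]-3,4-dihydro-2H-chromene-3,4-diyl diacetate; 8 penta-O-benzyl-epigallocatechin (2–3 equiv, excess recovered)
Product: 13 (2R,3S,4S)-7-(benzyloxy)-4-{(2R,3R)-5,7-bis(benzyloxy)-3-hydroxy-2-[3,4,5-tris(benzyloxy)phenyl]-3,4-dihydro-2H-chromen-8-yl}-2-[3,4,5-tris(benzyloxy)phenyl]-3,4-dihydro-2H-chromen-3-yl acetate
Conditions: TMSOTf (0.1 equiv), CH2Cl2, −78 to −30 °C; Et3N quench
Reagents that add atoms: none
Why: Friedel–Crafts alkylation of the SN1 type, in which the 4-acetate ionises to the benzylic cation stabilised by the para 7-benzyloxy group, the 3-acetoxy group on the β-face assists and shields that face, and the most accessible nucleophilic carbon of 8 (C8, between O1 and the 7-benzyloxy group, not C6 between two benzyloxy groups) should attack from the α-face to give the 3,4-trans (4S) interflavan bond, as known for benzylated flavan-3-ol donors and acceptors.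

Step 10
Reactants: 13 (3-O-acetyl nona-O-benzyl dimer)
Product: 14 (2R,3S,4S)-7-(benzyloxy)-4-{(2R,3R)-5,7-bis(benzyloxy)-3-hydroxy-2-[3,4,5-tris(benzyloxy)phenyl]-3,4-dihydro-2H-chromen-8-yl}-2-[3,4,5-tris(benzyloxy)phenyl]-3,4-dihydro-2H-chromen-3-ol
Conditions: K2CO3 (cat.), MeOH/THF (1:1), 40 °C
Reagents that add atoms: none
Why: Base-catalysed transesterification removes the hindered 3-acetate as methyl acetate, and no epimerisable centre is present.

Step 11
Reactants: 14 (nona-O-benzyl dimer)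
Product: 15 robinetinidol-(4α→8)-epigallocatechin, (2R,3S,4S)-4-[(2R,3R)-3,5,7-trihydroxy-2-(3,4,5-trihydroxyphenyl)-3,4-dihydro-2H-chromen-8-yl]-2-(3,4,5-trihydroxyphenyl)-3,4-dihydro-2H-chromene-3,7-diol
Conditions: H2 (1 atm), Pd(OH)2/C, THF/MeOH/H2O, rt; filtration and lyophilisation under argon
Reagents that add atoms: none
Why: Hydrogenolysis of the nine benzyl ethers over Pd(OH)2/C, a standard last step for benzylated proanthocyanidins under which the ring C ether bonds and the interflavan C–C bond should survive.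

**Compound list**

1 | 3,4,5-tris(benzyloxy)benzaldehyde | O=Cc1cc(OCc2ccccc2)c(OCc2ccccc2)c(OCc2ccccc2)c1 | starting material
2 | (2E)-3-[3,4,5-tris(benzyloxy)phenyl]prop-2-enal | O=C/C=C/c1cc(OCc2ccccc2)c(OCc2ccccc2)c(OCc2ccccc2)c1 | intermediate
3 | 2,4,6-trihydroxybenzaldehyde | O=Cc1c(O)cc(O)cc1O | starting material
4 | 4,6-bis(benzyloxy)-2-hydroxybenzaldehyde | O=Cc1c(O)cc(OCc2ccccc2)cc1OCc1ccccc1 | intermediate
5 | (2R)-5,7-bis(benzyloxy)-2-[3,4,5-tris(benzyloxy)phenyl]-2H-chromene-3-carbaldehyde | c1c(OCc3ccccc3)cc(OCc3ccccc3)c2c1O[C@H](c1cc(OCc3ccccc3)c(OCc3ccccc3)c(OCc3ccccc3)c1)C(C=O)=C2 | intermediate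
6 | (2R)-5,7-bis(benzyloxy)-2-[3,4,5-tris(benzyloxy)phenyl]-2H-chromen-3-yl formate (enol formate) | c1c(OCc3ccccc3)cc(OCc3ccccc3)c2c1O[C@H](c1cc(OCc3ccccc3)c(OCc3ccccc3)c(OCc3ccccc3)c1)C(OC=O)=C2 | intermediate (not isolated)
7 | (2R)-5,7-bis(benzyloxy)-2-[3,4,5-tris(benzyloxy)phenyl]-2H-chromen-3(4H)-one | c1c(OCc3ccccc3)cc(OCc3ccccc3)c2c1O[C@H](c1cc(OCc3ccccc3)c(OCc3ccccc3)c(OCc3ccccc3)c1)C(=O)C2 | intermediate
8 | (2R,3R)-5,7-bis(benzyloxy)-2-[3,4,5-tris(benzyloxy)phenyl]-3,4-dihydro-2H-chromen-3-ol | c1c(OCc3ccccc3)cc(OCc3ccccc3)c2c1O[C@H](c1cc(OCc3ccccc3)c(OCc3ccccc3)c(OCc3ccccc3)c1)[C@H](O)C2 | intermediate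
9 | (+)-dihydrorobinetin, (2R,3R)-3,7-dihydroxy-2-(3,4,5-trihydroxyphenyl)-2,3-dihydro-4H-chromen-4-one | Oc1ccc2c(c1)O[C@H](c1cc(O)c(O)c(O)c1)[C@@H](O)C2=O | starting material
10 | (2R,3R)-7-(benzyloxy)-3-hydroxy-2-[3,4,5-tris(benzyloxy)phenyl]-2,3-dihydro-4H-chromen-4-one | C(c1ccccc1)Oc1ccc2c(c1)O[C@H](c1cc(OCc3ccccc3)c(OCc3ccccc3)c(OCc3ccccc3)c1)[C@@H](O)C2=O | intermediate
11 | (2R,3S,4R)-7-(benzyloxy)-2-[3,4,5-tris(benzyloxy)phenyl]-3,4-dihydro-2H-chromene-3,4-diol | C(c1ccccc1)Oc1ccc2c(c1)O[C@H](c1cc(OCc3ccccc3)c(OCc3ccccc3)c(OCc3ccccc3)c1)[C@@H](O)[C@@H]2O | intermediate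
12 | (2R,3R,4R)-7-(benzyloxy)-2-[3,4,5-tris(benzyloxy)phenyl]-3,4-dihydro-2H-chromene-3,4-diyl diacetate | C(c1ccccc1)Oc1ccc2c(c1)O[C@H](c1cc(OCc3ccccc3)c(OCc3ccccc3)c(OCc3ccccc3)c1)[C@@H](OC(C)=O)[C@@H]2OC(C)=O | intermediate
13 | (2R,3S,4S)-7-(benzyloxy)-4-{(2R,3R)-5,7-bis(benzyloxy)-3-hydroxy-2-[3,4,5-tris(benzyloxy)phenyl]-3,4-dihydro-2H-chromen-8-yl}-2-[3,4,5-tris(benzyloxy)phenyl]-3,4-dihydro-2H-chromen-3-yl acetate | C(c1ccccc1)Oc1ccc2c(c1)O[C@H](c1cc(OCc3ccccc3)c(OCc3ccccc3)c(OCc3ccccc3)c1)[C@@H](OC(C)=O)[C@@H]2c1c(OCc3ccccc3)cc(OCc3ccccc3)c2c1O[C@H](c1cc(OCc3ccccc3)c(OCc3ccccc3)c(OCc3ccccc3)c1)[C@H](O)C2 | intermediate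
14 | (2R,3S,4S)-7-(benzyloxy)-4-{(2R,3R)-5,7-bis(benzyloxy)-3-hydroxy-2-[3,4,5-tris(benzyloxy)phenyl]-3,4-dihydro-2H-chromen-8-yl}-2-[3,4,5-tris(benzyloxy)phenyl]-3,4-dihydro-2H-chromen-3-ol | C(c1ccccc1)Oc1ccc2c(c1)O[C@H](c1cc(OCc3ccccc3)c(OCc3ccccc3)c(OCc3ccccc3)c1)[C@@H](O)[C@@H]2c1c(OCc3ccccc3)cc(OCc3ccccc3)c2c1O[C@H](c1cc(OCc3ccccc3)c(OCc3ccccc3)c(OCc3ccccc3)c1)[C@H](O)C2 | intermediate
15 | robinetinidol-(4α→8)-epigallocatechin, (2R,3S,4S)-4-[(2R,3R)-3,5,7-trihydroxy-2-(3,4,5-trihydroxyphenyl)-3,4-dihydro-2H-chromen-8-yl]-2-(3,4,5-trihydroxyphenyl)-3,4-dihydro-2H-chromene-3,7-diol | Oc1ccc2c(c1)O[C@H](c1cc(O)c(O)c(O)c1)[C@@H](O)[C@@H]2c1c(O)cc(O)c2c1O[C@H](c1cc(O)c(O)c(O)c1)[C@H](O)C2 | target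

**Step count**

Total: 11 steps. Longest linear sequence: 7 steps (step 1 or 2, then steps 3, 4, 5, 9, 10, 11).

**Steps most likely to fail**

Step 3. The aldol closure at the doubly ortho-substituted, electron-rich formyl carbon of 4 may be slow. Reversible oxa-Michael adducts could then accumulate and retro-oxa-Michael addition could erode the enantiomeric purity. The fallback sets out from 2 and 4 and returns at 7; ring C is still closed through C3–C4, now by olefin metathesis.
- 2 is reduced (NaBH4, CeCl3, MeOH) to (2E)-3-[3,4,5-tris(benzyloxy)phenyl]prop-2-en-1-ol F1, which is converted (ClCO2Me, pyridine) into its methyl carbonate F2.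
- 4 is methylenated (Ph3P=CH2, THF) to 3,5-bis(benzyloxy)-2-vinylphenol F3.
- Iridium-catalysed allylic etherification of F3 with F2 should give the branched (S)-1-arylallyl aryl ether F4. Conditions: [Ir(cod)Cl]2, the enantiomer of O,O'-(1,1'-binaphthalene-2,2'-diyl) N,N-bis(1-phenylethyl)phosphoramidite that leads to the (S)-ether, K3PO4, THF.
- Ring-closing metathesis with the second-generation Grubbs catalyst [RuCl2(=CHPh)(PCy3)(H2IMes)] should give the (2S)-flav-3-ene F5.
- Hydroboration (BH3·THF) anti to the 2-aryl group gives the 2,3-trans flavan-3-ylborane F6 (not isolated), which is oxidised (H2O2, NaOH) to the (2R,3S)-alcohol F7.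
- Dess–Martin oxidation of F7 gives 7.

Step 4. The electron-rich enol formate may be epoxidised, or the alkoxyarenes oxidised, by excess peracid. Configuration at C2 may also be lost by enolisation when the base-sensitive flavan-3-one is set free. The fallback sets out from 5 and returns at 8 without passing through the ketone. The oxidation is stopped at the enol formate 6, which is isolated by non-aqueous work-up and hydrogenated at C3=C4 with [Ir(cod)(PCy3)(py)]PF6 and H2 in CH2Cl2. Hydrogen should add to the face anti to the 2-aryl group and give (2R,3R)-5,7-bis(benzyloxy)-2-[3,4,5-tris(benzyloxy)phenyl]-3,4-dihydro-2H-chromen-3-yl formate F8. Its formyl group is removed (K2CO3, MeOH) to give 8.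

Step 9. The 5-deoxy benzylic acetate may ionise sluggishly, with loss of H3 from the cation (elimination). Attack through C6 in place of C8 and further alkylation of the product to oligomers are also possible. The fallback sets out from 8 and 9 and returns at 15 by a union of the free phenols. 8 is debenzylated (H2, Pd(OH)2/C) to (−)-epigallocatechin F9, and 9 is reduced (NaBH4, EtOH) to the free (2R,3S,4R)-flavan-3,4-diol (leucorobinetinidin) F10. F10 and an excess of F9 are condensed in 0.1 M aqueous HCl at room temperature, the classical acid-catalysed coupling of 5-deoxyflavan-3,4-diols with phloroglucinol-type flavan-3-ols. This should give 15 directly together with its 4β and 4→6 isomers, to be separated on Sephadex LH-20.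

**Further compounds**

F1 | step 3 | (2E)-3-[3,4,5-tris(benzyloxy)phenyl]prop-2-en-1-ol | OC/C=C/c1cc(OCc2ccccc2)c(OCc2ccccc2)c(OCc2ccccc2)c1
F2 | step 3 | methyl (2E)-3-[3,4,5-tris(benzyloxy)phenyl]prop-2-en-1-yl carbonate | COC(=O)OC/C=C/c1cc(OCc2ccccc2)c(OCc2ccccc2)c(OCc2ccccc2)c1
F3 | step 3 | 3,5-bis(benzyloxy)-2-vinylphenol | C=Cc1c(O)cc(OCc2ccccc2)cc1OCc1ccccc1
F4 | step 3 | 1,5-bis(benzyloxy)-2-ethenyl-3-({(1S)-1-[3,4,5-tris(benzyloxy)phenyl]prop-2-en-1-yl}oxy)benzene | C=Cc1c(OCc2ccccc2)cc(OCc2ccccc2)cc1O[C@H](c1cc(OCc2ccccc2)c(OCc2ccccc2)c(OCc2ccccc2)c1)C=C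
F5 | step 3 | (2S)-5,7-bis(benzyloxy)-2-[3,4,5-tris(benzyloxy)phenyl]-2H-chromene | c1c(OCc3ccccc3)cc(OCc3ccccc3)c2c1O[C@H](c1cc(OCc3ccccc3)c(OCc3ccccc3)c(OCc3ccccc3)c1)C=C2
F6 | step 3 | 2,3-trans-{5,7-bis(benzyloxy)-2-[3,4,5-tris(benzyloxy)phenyl]-3,4-dihydro-2H-chromen-3-yl}borane (boron trans to the 2-aryl group, not isolated) | c1c(OCc3ccccc3)cc(OCc3ccccc3)c2c1O[C@H](c1cc(OCc3ccccc3)c(OCc3ccccc3)c(OCc3ccccc3)c1)[C@@H](B)C2
F7 | step 3 | (2R,3S)-5,7-bis(benzyloxy)-2-[3,4,5-tris(benzyloxy)phenyl]-3,4-dihydro-2H-chromen-3-ol | c1c(OCc3ccccc3)cc(OCc3ccccc3)c2c1O[C@H](c1cc(OCc3ccccc3)c(OCc3ccccc3)c(OCc3ccccc3)c1)[C@@H](O)C2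
F8 | step 4 | (2R,3R)-5,7-bis(benzyloxy)-2-[3,4,5-tris(benzyloxy)phenyl]-3,4-dihydro-2H-chromen-3-yl formate | c1c(OCc3ccccc3)cc(OCc3ccccc3)c2c1O[C@H](c1cc(OCc3ccccc3)c(OCc3ccccc3)c(OCc3ccccc3)c1)[C@H](OC=O)C2
F9 | step 9 | (−)-epigallocatechin, (2R,3R)-2-(3,4,5-trihydroxyphenyl)-3,4-dihydro-2H-chromene-3,5,7-triol | c1c(O)cc(O)c2c1O[C@H](c1cc(O)c(O)c(O)c1)[C@H](O)C2
F10 | step 9 | leucorobinetinidin, (2R,3S,4R)-2-(3,4,5-trihydroxyphenyl)-3,4-dihydro-2H-chromene-3,4,7-triol | Oc1ccc2c(c1)O[C@H](c1cc(O)c(O)c(O)c1)[C@@H](O)[C@@H]2O
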